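Chain numbering runs from the ester carbon C1 to the brominated C20. The only ring is the oxolane O/C5/C6/C7/C8, trans-substituted at C5 (R) and C8 (S).
Enabling feature: C5 is both a ring ether carbon and the anchor of the C4–C1 arm. O–C5 and C5–C4 can therefore be made in one operation when an allyl group on the future ring oxygen migrates to a carbenoid C5; the C6 ketone this leaves is deleted afterwards.
Cuts, in retrosynthetic order: C10–C11 (Sonogashira), C9≡C10 (aldehyde-to-alkyne homologation), C2=C3 (acrylate cross-metathesis), C6–O (deoxygenation), then O–C5 together with C5–C4 (ylide closure and [2,3]-shift). In the side arm the cut is C18–C19 (alkenyl–alkenyl coupling).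
Forward order: dimethyl (S)-malate is taken to an allyl ether diazoketone, the oxolane closes in the carbenoid step, and C6 is deoxygenated. The allyl group is then grown to the butanoate, the silyloxymethyl group becomes the C9≡C10 alkyne, and the C11–C20 bromo-iodo-triene from octa-1,7-diyne is attached last.
Stereochemistry: C8 is the malate carbinol carbon, carried through unchanged, and C5 is set trans to it in the rearrangement. The three E-alkenes come from syn hydrozirconation and from stereoretentive couplings of (E)-1-bromo-2-iodoethene.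

Key step: step 6

Remark: in SMILES the cyclopentadienyl ligands on zirconium are written as σ-bonded C5H5 rings; the C6 carbinol of 11 and 12 is drawn as the expected major epimer, though either epimer serves; the CIP label of C5 reads S in 13 and 15 only because the unsaturated chain outranks ring carbon C6, the spatial arrangement being unchanged.

Step 1
Reactants: 1 dimethyl (S)-malate
Product: 2 methyl (S)-3,4-dihydroxybutanoate
Conditions: BH3·SMe2 (1.05 equiv), NaBH4 (5 mol%), THF, 0 °C → rt; MeOH quench
Reagents that add atoms: none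
Why: Hydroxyl-directed chemoselective borane reduction, in which the free carbinol forms an alkoxyborane that delivers hydride through a five-membered chelate to the neighbouring ester only, leaving the stereocentre (future C8) untouched.

Step 2
Reactants: 2 methyl (S)-3,4-dihydroxybutanoate
Product: 3 methyl (S)-4-[(tert-butyldiphenylsilyl)oxy]-3-hydroxybutanoate
Conditions: TBDPSCl (1.05 equiv), imidazole, CH2Cl2, 0 °C → rt
Reagents that add atoms: tert-butyl(chloro)diphenylsilane, CC(C)(C)[Si](Cl)(c1ccccc1)c1ccccc1
Why: Selective silyl ether formation, since the bulky silyl chloride reacts at the primary hydroxyl far faster than at the secondary one, and the TBDPS ether should withstand the acid, base, hydride, radical and hydrogenation steps ahead.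

Step 3
Reactants: 3 methyl (S)-4-[(tert-butyldiphenylsilyl)oxy]-3-hydroxybutanoate; 4 allyl 2,2,2-trichloroacetimidate
Product: 5 methyl (S)-3-(allyloxy)-4-[(tert-butyldiphenylsilyl)oxy]butanoate
Conditions: 4 (1.5 equiv), TfOH (5 mol%), cyclohexane–CH2Cl2 (2:1), 0 °C → rt
Reagents that add atoms: none
Why: Acid-catalysed O-alkylation with a trichloroacetimidate transfers the allyl group without forming an alkoxide, which would invite β-elimination of the β-hydroxy ester or 1,2-silyl migration, and the C–O bond at the stereocentre stays intact.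

Step 4
Reactants: 5 methyl (S)-3-(allyloxy)-4-[(tert-butyldiphenylsilyl)oxy]butanoate
Product: 6 (S)-3-(allyloxy)-4-[(tert-butyldiphenylsilyl)oxy]butanoic acid
Conditions: LiOH·H2O, THF–H2O (3:1), 0 °C → rt; then 1 M HCl to pH 3
Reagents that add atoms: lithium hydroxide, [Li+].[OH-] (its oxygen becomes the acid OH)
Why: Ester saponification by acyl–oxygen cleavage at low temperature should be mild enough to leave the TBDPS ether and the β-alkoxy group in place.

Step 5
Reactants: 6 (S)-3-(allyloxy)-4-[(tert-butyldiphenylsilyl)oxy]butanoic acid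
Product: 8 (S)-4-(allyloxy)-5-[(tert-butyldiphenylsilyl)oxy]-1-diazopentan-2-one, via mixed isobutyl carbonic anhydride 7 (not isolated)
Conditions: i-BuOCOCl, Et3N, Et2O, 0 °C; then ethereal CH2N2 (excess), 0 °C → rt
Reagents that add atoms: isobutyl chloroformate, CC(C)COC(=O)Cl (atoms held only in 7); diazomethane, C=[N+]=[N-]
Why: Acylation of diazomethane by a mixed carbonic anhydride (the first stage of the Arndt–Eistert protocol) takes place at the more electrophilic acyl carbonyl, and this activation spares the silyl and allyl ethers.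

Step 6
Reactants: 8 (S)-4-(allyloxy)-5-[(tert-butyldiphenylsilyl)oxy]-1-diazopentan-2-one
Product: 10 (2R,5S)-2-allyl-5-{[(tert-butyldiphenylsilyl)oxy]methyl}oxolan-3-one, via cyclic oxonium ylide 9 (not isolated)
Conditions: Cu(acac)2 (10 mol%), THF, reflux, slow addition of 8
Reagents that add atoms: none
Why: Cu(acac)2, a divalent copper precatalyst, expels N2 from 8 to give an electrophilic copper carbenoid at the future C5; a lone pair of the allyl ether oxygen, held five atoms away, attacks this carbon, forms O–C5 and gives the metal-associated cyclic oxonium ylide 9. The allyl group then travels suprafacially from oxygen to C5 with allylic transposition through a five-membered envelope transition state ([2,3]-sigmatropic rearrangement), which forms C5–C4, cancels the charges and leaves the C6 ketone. The closest known reaction type is this same tandem, namely copper- or rhodium-carbenoid oxonium ylide formation and [2,3]-shift of allyl ether α-diazoketones to trans-2,5-disubstituted oxolan-3-ones. The oxolane (O, C5–C8) closes by intramolecular O-alkylation at the carbenoid carbon, a five-membered closure that is exo with respect to the breaking copper–carbon bond. The one new stereocentre, C5, is governed by the resident C8: in the ylide the allyl group on oxygen lies anti to the pseudo-equatorial silyloxymethyl group and is delivered to the ring face it already occupies, which should give the trans (2R,5S) ketone. The step needs ylide formation to outrun C–H insertion, [1,2]-shift and carbene dimerisation, and this is secured by the mild acetylacetonate-ligated copper carbenoid, the 1,5 spacing of carbenoid carbon and ether oxygen, the unhindered allyl terminus and the slow addition of 8 to the hot catalyst solution.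

Step 7
Reactants: 10 (2R,5S)-2-allyl-5-{[(tert-butyldiphenylsilyl)oxy]methyl}oxolan-3-one
Product: 11 (2R,3R,5S)-2-allyl-5-{[(tert-butyldiphenylsilyl)oxy]methyl}oxolan-3-ol
Conditions: NaBH4, MeOH, 0 °C
Reagents that add atoms: none
Why: Borohydride carbonyl reduction, in which hydride should approach the face away from the adjacent C5 allyl group to give mainly the 2,3-cis (3R) alcohol; this centre is erased in step 9, so the selectivity is of no consequence.

Step 8
Reactants: 11 (2R,3R,5S)-2-allyl-5-{[(tert-butyldiphenylsilyl)oxy]methyl}oxolan-3-ol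
Product: 12 O-[(2R,3R,5S)-2-allyl-5-{[(tert-butyldiphenylsilyl)oxy]methyl}oxolan-3-yl] 1H-imidazole-1-carbothioate
Conditions: 1,1'-thiocarbonyldiimidazole (2 equiv), DMAP (10 mol%), THF, reflux
Reagents that add atoms: 1,1'-thiocarbonyldiimidazole, S=C(n1ccnc1)n1ccnc1
Why: Thiocarbonylation of a secondary alcohol in preparation for Barton–McCombie deoxygenation runs under neutral conditions, so no alkoxide is generated in a molecule that carries a silyl ether.

Step 9
Reactants: 12 O-[(2R,3R,5S)-2-allyl-5-{[(tert-butyldiphenylsilyl)oxy]methyl}oxolan-3-yl] 1H-imidazole-1-carbothioate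
Product: 13 (2S,5S)-2-allyl-5-{[(tert-butyldiphenylsilyl)oxy]methyl}oxolane (trans)
Conditions: Bu3SnH (1.5 equiv), AIBN (10 mol%), toluene, 90 °C
Reagents that add atoms: none
Why: Barton–McCombie radical deoxygenation, in which the secondary C6 radical should abstract hydrogen from the stannane faster than it can close onto the allyl group (only slow 4-exo or 5-endo modes are open), while C5 and C8 take no part.

Step 10
Reactants: 13 (2S,5S)-2-allyl-5-{[(tert-butyldiphenylsilyl)oxy]methyl}oxolane; 14 methyl acrylate
Product: 15 methyl (E)-4-[(2S,5S)-5-{[(tert-butyldiphenylsilyl)oxy]methyl}oxolan-2-yl]but-2-enoate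
Conditions: 14 (5 equiv), second-generation Hoveyda–Grubbs catalyst (5 mol%), CH2Cl2, 40 °C
Reagents that add atoms: none
Why: Olefin cross-metathesis between a reactive terminal alkene and an electron-poor acrylate that hardly homodimerises favours the E-configured cross product, and it is placed after ketone removal so that no carbonyl-acidified C5–H sits next to the new enoate.

Step 11
Reactants: 15 methyl (E)-4-[(2S,5S)-5-{[(tert-butyldiphenylsilyl)oxy]methyl}oxolan-2-yl]but-2-enoate
Product: 16 methyl 4-[(2R,5S)-5-{[(tert-butyldiphenylsilyl)oxy]methyl}oxolan-2-yl]butanoate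
Conditions: H2 (1 atm), Pd/C (10 wt%), EtOAc, rt
Reagents that add atoms: none
Why: Heterogeneous catalytic hydrogenation saturates the conjugated alkene, while the ester, silyl ether and oxolane are inert under one atmosphere of hydrogen.

Step 12
Reactants: 16 methyl 4-[(2R,5S)-5-{[(tert-butyldiphenylsilyl)oxy]methyl}oxolan-2-yl]butanoate
Product: 17 methyl 4-[(2R,5S)-5-(hydroxymethyl)oxolan-2-yl]butanoate
Conditions: TBAF, AcOH (1:1), THF, 0 °C → rt
Reagents that add atoms: none
Why: Fluoride-mediated silyl ether cleavage is buffered with acetic acid so that neither basic fluoride nor the liberated alkoxide attacks the methyl ester.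

Step 13
Reactants: 17 methyl 4-[(2R,5S)-5-(hydroxymethyl)oxolan-2-yl]butanoate
Product: 18 methyl 4-[(2R,5S)-5-formyloxolan-2-yl]butanoate
Conditions: Dess–Martin periodinane, CH2Cl2, 0 °C → rt; used at once
Reagents that add atoms: none
Why: Dess–Martin oxidation of a primary alcohol under non-basic conditions stops at the aldehyde and should not epimerise the α-alkoxy centre C8.

Step 14
Reactants: 18 methyl 4-[(2R,5S)-5-formyloxolan-2-yl]butanoate
Product: 19 methyl 4-[(2R,5S)-5-ethynyloxolan-2-yl]butanoate
Conditions: dimethyl (1-diazo-2-oxopropyl)phosphonate, K2CO3, MeOH, 0 °C → rt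
Reagents that add atoms: dimethyl (1-diazo-2-oxopropyl)phosphonate, COP(=O)(OC)C(=[N+]=[N-])C(C)=O (its diazo carbon becomes C10)
Why: The Ohira–Bestmann variant of the Seyferth–Gilbert homologation turns the aldehyde into the terminal alkyne with a weak base in methanol, a medium in which exchange at the methyl ester is degenerate, and the low starting temperature should keep C8 from epimerising.

Step 15
Reactants: 20 acetylene
Product: 21 (E)-1-bromo-2-iodoethene
Conditions: IBr, 48% aq HBr, 0 °C, acetylene stream
Reagents that add atoms: iodine monobromide, BrI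
Why: Electrophilic anti addition of iodine monobromide to acetylene through a bridged iodonium ion should give the E-dihaloethene.

Step 16
Reactants: 22 octa-1,7-diyne; 21 (E)-1-bromo-2-iodoethene
Product: 24 (1E,3E)-1-bromodeca-1,3-dien-9-yne, via alkenylzirconocene chloride 23 (not isolated)
Conditions: Cp2Zr(H)Cl (1 equiv), 22 (4 equiv), THF, rt; excess 22 evaporated; then 21 (1.2 equiv), Pd(PPh3)4 (5 mol%), ZnBr2 (20 mol%), THF, 0 °C → rt
Reagents that add atoms: Cp2Zr(H)Cl, [H][Zr](Cl)(C1C=CC=C1)C1C=CC=C1 (Zr, Cl and Cp atoms held only in 23)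
Why: Hydrozirconation (syn, zirconium at the terminal carbon) is followed by Negishi-type palladium-catalysed alkenyl–alkenyl coupling, in which zerovalent palladium inserts into the carbon–iodine bond of 21 much faster than into its carbon–bromine bond, both partners keep their geometry, and the excess of volatile diyne limits double hydrozirconation.

Step 17
Reactants: 24 (1E,3E)-1-bromodeca-1,3-dien-9-yne
Product: 26 (1E,3E,9E)-1-bromo-10-iododeca-1,3,9-triene, via alkenylzirconocene chloride 25 (not isolated)
Conditions: Cp2Zr(H)Cl (1.1 equiv), THF, 0 °C → rt, dark; then I2 (1.0 equiv), THF, −78 → 0 °C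
Reagents that add atoms: iodine, [I][I]; Cp2Zr(H)Cl, [H][Zr](Cl)(C1C=CC=C1)C1C=CC=C1 (Zr, Cl and Cp atoms held only in 25)
Why: In this hydrozirconation–iodinolysis the terminal alkyne should react with Cp2Zr(H)Cl far faster than the 1,2-disubstituted double bonds of the bromodiene, and syn addition followed by retentive cleavage of the carbon–zirconium bond fixes the 9E geometry.

Step 18
Reactants: 19 methyl 4-[(2R,5S)-5-ethynyloxolan-2-yl]butanoate; 26 (1E,3E,9E)-1-bromo-10-iododeca-1,3,9-triene
Product: 27 methyl 4-{(2R,5S)-5-[(3E,9E,11E)-12-bromododeca-3,9,11-trien-1-yn-1-yl]oxolan-2-yl}butanoate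
Conditions: 26 (1.3 equiv), Pd(PPh3)4 (5 mol%), CuI (10 mol%), i-Pr2NH, degassed THF, 0 °C → rt
Reagents that add atoms: none
Why: In this Sonogashira coupling, oxidative addition of zerovalent palladium to the alkenyl iodide is far faster than to an alkenyl bromide at or below room temperature, so with 26 in slight excess the alkyne should be consumed at C11 with retention of the E geometry while the bromodiene, the ester and both stereocentres survive.

Compound list
1 | dimethyl (S)-malate (dimethyl L-malate) | COC(=O)C[C@H](O)C(=O)OC | starting material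
2 | methyl (S)-3,4-dihydroxybutanoate | COC(=O)C[C@H](O)CO | intermediate
3 | methyl (S)-4-[(tert-butyldiphenylsilyl)oxy]-3-hydroxybutanoate | COC(=O)C[C@H](O)CO[Si](c1ccccc1)(c1ccccc1)C(C)(C)C | intermediate
4 | allyl 2,2,2-trichloroacetimidate | C=CCOC(=N)C(Cl)(Cl)Cl | starting material
5 | methyl (S)-3-(allyloxy)-4-[(tert-butyldiphenylsilyl)oxy]butanoate | COC(=O)C[C@H](OCC=C)CO[Si](c1ccccc1)(c1ccccc1)C(C)(C)C | intermediate
6 | (S)-3-(allyloxy)-4-[(tert-butyldiphenylsilyl)oxy]butanoic acid | OC(=O)C[C@H](OCC=C)CO[Si](c1ccccc1)(c1ccccc1)C(C)(C)C | intermediate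
7 | (S)-3-(allyloxy)-4-[(tert-butyldiphenylsilyl)oxy]butanoic isobutyl carbonic anhydride | CC(C)COC(=O)OC(=O)C[C@H](OCC=C)CO[Si](c1ccccc1)(c1ccccc1)C(C)(C)C | intermediate
8 | (S)-4-(allyloxy)-5-[(tert-butyldiphenylsilyl)oxy]-1-diazopentan-2-one | [N-]=[N+]=CC(=O)C[C@H](OCC=C)CO[Si](c1ccccc1)(c1ccccc1)C(C)(C)C | intermediate
9 | (5S)-1-allyl-5-{[(tert-butyldiphenylsilyl)oxy]methyl}-3-oxooxolan-1-ium-2-ide | C=CC[O+]1[CH-]C(=O)C[C@H]1CO[Si](c2ccccc2)(c2ccccc2)C(C)(C)C | intermediate
10 | (2R,5S)-2-allyl-5-{[(tert-butyldiphenylsilyl)oxy]methyl}oxolan-3-one | C=CC[C@@H]1C(=O)C[C@@H](CO[Si](c2ccccc2)(c2ccccc2)C(C)(C)C)O1 | intermediate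
11 | (2R,3R,5S)-2-allyl-5-{[(tert-butyldiphenylsilyl)oxy]methyl}oxolan-3-ol | C=CC[C@@H]1[C@H](O)C[C@@H](CO[Si](c2ccccc2)(c2ccccc2)C(C)(C)C)O1 | intermediate
12 | O-[(2R,3R,5S)-2-allyl-5-{[(tert-butyldiphenylsilyl)oxy]methyl}oxolan-3-yl] 1H-imidazole-1-carbothioate | C=CC[C@@H]1[C@H](OC(=S)n2ccnc2)C[C@@H](CO[Si](c3ccccc3)(c3ccccc3)C(C)(C)C)O1 | intermediate
13 | (2S,5S)-2-allyl-5-{[(tert-butyldiphenylsilyl)oxy]methyl}oxolane (trans) | C=CC[C@@H]1CC[C@@H](CO[Si](c2ccccc2)(c2ccccc2)C(C)(C)C)O1 | intermediate
14 | methyl acrylate | C=CC(=O)OC | starting material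
15 | methyl (E)-4-[(2S,5S)-5-{[(tert-butyldiphenylsilyl)oxy]methyl}oxolan-2-yl]but-2-enoate | COC(=O)/C=C/C[C@@H]1CC[C@@H](CO[Si](c2ccccc2)(c2ccccc2)C(C)(C)C)O1 | intermediate
16 | methyl 4-[(2R,5S)-5-{[(tert-butyldiphenylsilyl)oxy]methyl}oxolan-2-yl]butanoate | COC(=O)CCC[C@@H]1CC[C@@H](CO[Si](c2ccccc2)(c2ccccc2)C(C)(C)C)O1 | intermediate
17 | methyl 4-[(2R,5S)-5-(hydroxymethyl)oxolan-2-yl]butanoate | COC(=O)CCC[C@@H]1CC[C@@H](CO)O1 | intermediate
18 | methyl 4-[(2R,5S)-5-formyloxolan-2-yl]butanoate | COC(=O)CCC[C@@H]1CC[C@@H](C=O)O1 | intermediate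
19 | methyl 4-[(2R,5S)-5-ethynyloxolan-2-yl]butanoate | COC(=O)CCC[C@@H]1CC[C@@H](C#C)O1 | intermediate
20 | acetylene | C#C | starting material
21 | (E)-1-bromo-2-iodoethene | Br/C=C/I | intermediate
22 | octa-1,7-diyne | C#CCCCCC#C | starting material
23 | chlorobis(cyclopentadienyl)[(E)-oct-1-en-7-yn-1-yl]zirconium | C#CCCCC/C=C/[Zr](Cl)(C1C=CC=C1)C1C=CC=C1 | intermediate
24 | (1E,3E)-1-bromodeca-1,3-dien-9-yne | Br/C=C/C=C/CCCCC#C | intermediate
25 | [(1E,7E,9E)-10-bromodeca-1,7,9-trien-1-yl]chlorobis(cyclopentadienyl)zirconium | Br/C=C/C=C/CCCC/C=C/[Zr](Cl)(C1C=CC=C1)C1C=CC=C1 | intermediate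
26 | (1E,3E,9E)-1-bromo-10-iododeca-1,3,9-triene | Br/C=C/C=C/CCCC/C=C/I | intermediate
27 | methyl 4-{(2R,5S)-5-[(3E,9E,11E)-12-bromododeca-3,9,11-trien-1-yn-1-yl]oxolan-2-yl}butanoate (CNP0231094.2) | COC(=O)CCC[C@@H]1CC[C@@H](C#C/C=C/CCCC/C=C/C=C/Br)O1 | target

Total step count: 18. Longest linear sequence: 15 steps (steps 1–14, then step 18). Steps 15–17 build the side arm in parallel.

Steps most likely to fail

Step 16. The diyne may be hydrozirconated at both ends. More seriously, palladium may insert a second time, into the carbon–bromine bond of the freshly formed bromodiene, so that 23 is consumed in over-coupling.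
The fallback sets out from 23 and comes back at 24. It brings bromine in only after all palladium chemistry is over.
- 23 is quenched with I2 (THF, 0 °C) to give (E)-1-iodooct-1-en-7-yne F1.
- Stille coupling of F1 with an excess of commercial (E)-1,2-bis(tributylstannyl)ethene (PdCl2(MeCN)2, DMF, rt) should give tributyl[(1E,3E)-deca-1,3-dien-9-yn-1-yl]stannane F2.
- Bromodestannylation of F2 with NBS (CH2Cl2, −78 → 0 °C) proceeds with retention and delivers 24.

Step 18. Halide discrimination may erode: palladium may also insert into the bromodiene of 26 or of the product, which leads to oligomerisation. Copper-mediated homocoupling of the alkyne is a further loss.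
The fallback sets out from 19 and from 25, and comes back at 27. It reverses the polarity of the C10–C11 union and uses no palladium.
- 19 is brominated (NBS, AgNO3 10 mol%, acetone, rt) to methyl 4-[(2R,5S)-5-(bromoethynyl)oxolan-2-yl]butanoate F3.
- 25 is generated from 24 as in step 17, with the iodine quench omitted.
- F3 is joined to 25 under CuCl catalysis (THF, rt). This is a known alkenylzirconocene–haloalkyne coupling that retains the alkene geometry and leaves alkenyl bromides alone, and it gives 27 directly.

Step 14. The α-alkoxy aldehyde may epimerise at C8 under carbonate in methanol before the homologation takes place.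
The fallback sets out from 18 and comes back at 19. It removes the carbonyl group under neutral conditions first, so C8 ceases to be α to a carbonyl in the first operation.
- Ramirez dibromo-olefination (CBr4, PPh3, CH2Cl2, 0 °C) gives methyl 4-[(2R,5S)-5-(2,2-dibromoethenyl)oxolan-2-yl]butanoate F4.
- Palladium-catalysed hydrogenolysis of the more accessible trans carbon–bromine bond (Bu3SnH, Pd(PPh3)4, toluene, rt) gives methyl 4-{(2R,5S)-5-[(Z)-2-bromoethenyl]oxolan-2-yl}butanoate F5.
- Anti elimination of HBr with TBAF·3H2O in DMF furnishes 19.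

Further compounds
F1 | step 16 | (E)-1-iodooct-1-en-7-yne | I/C=C/CCCCC#C
F2 | step 16 | tributyl[(1E,3E)-deca-1,3-dien-9-yn-1-yl]stannane | CCCC[Sn](CCCC)(CCCC)/C=C/C=C/CCCCC#C
F3 | step 18 | methyl 4-[(2R,5S)-5-(bromoethynyl)oxolan-2-yl]butanoate | COC(=O)CCC[C@@H]1CC[C@@H](C#CBr)O1
F4 | step 14 | methyl 4-[(2R,5S)-5-(2,2-dibromoethenyl)oxolan-2-yl]butanoate | COC(=O)CCC[C@@H]1CC[C@@H](C=C(Br)Br)O1
F5 | step 14 | methyl 4-{(2R,5S)-5-[(Z)-2-bromoethenyl]oxolan-2-yl}butanoate | COC(=O)CCC[C@@H]1CC[C@@H](/C=C\Br)O1
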